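Rings: A, the 1,4-phenylene; B, the methoxy ring; C, the 1,3-phenylene; D, the phenol ring. The 18-membered ring is opened at the bond joining the CH2 of the C–D ethano bridge to the ring D carbon para to the phenolic oxygen. That ArCH2CH2–Ar' unit is the imprint of an anti-Markovnikov hydroboration of a ring C styrene followed by B-alkyl Suzuki–Miyaura coupling, and the para oxygen places the bromine needed on ring D. In one pot, 9-BBN turns the vinyl group of an open tetra-aryl chain into a primary alkylborane that closes the macrocycle onto the ring D bromide. The precursor carries an E-stilbene between rings A and B; one final hydrogenation saturates it and frees the phenol.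

Key step: step 6

Remark: the target has no stereocentre. The only stereo-element on the way is the E double bond of compounds 9, 10 and 11, which is removed in step 7.

Step 1
Reactants: 1 2-fluoro-3-methoxybenzaldehyde; 2 3-bromophenol
Product: 3 2-(3-bromophenoxy)-3-methoxybenzaldehyde
Conditions: K2CO3, DMAc, 130 °C
Reagents that add atoms: none
Why: Nucleophilic aromatic substitution (addition–elimination), in which the ortho formyl group activates the C–F bond of 1 toward the phenoxide of 2 while the aryl bromide stays inert under metal-free conditions.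

Step 2
Reactants: 3 2-(3-bromophenoxy)-3-methoxybenzaldehyde
Product: 4 2-(3-ethenylphenoxy)-3-methoxybenzaldehyde
Conditions: vinylboronic acid pinacol ester, Pd(PPh3)4 (3 mol %), K2CO3, 1,4-dioxane/H2O, 85 °C
Reagents that add atoms: vinylboronic acid pinacol ester, C=CB1OC(C)(C)C(C)(C)O1
Why: Suzuki–Miyaura coupling of the ring C bromide with a vinylboronate, a reaction that tolerates the aldehyde and installs the vinyl group before any second aryl bromide is present.

Step 3
Reactants: 5 2-(benzyloxy)phenol; 6 diethyl (4-bromobenzyl)phosphonate
Product: 7 diethyl {4-[2-(benzyloxy)phenoxy]benzyl}phosphonate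
Conditions: CuI (10 mol %), N,N-dimethylglycine (30 mol %), Cs2CO3, 1,4-dioxane, 100 °C
Reagents that add atoms: none
Why: Ullmann-type copper-catalysed diaryl ether synthesis, in which the electron-rich ortho-alkoxyphenoxide is a good nucleophile and the benzylic phosphonate is not deprotonated by carbonate.

Step 4
Reactants: 7 diethyl {4-[2-(benzyloxy)phenoxy]benzyl}phosphonate
Product: 8 diethyl {4-[2-(benzyloxy)-5-bromophenoxy]benzyl}phosphonate
Conditions: NBS (1.05 equiv), MeCN, 0 °C to rt, dark
Reagents that add atoms: N-bromosuccinimide, O=C1CCC(=O)N1Br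
Why: Electrophilic aromatic bromination of the doubly oxygenated ring D, where the alkoxy oxygen is a stronger para director than the aryloxy oxygen, so bromine should enter para to OBn, and polar dark conditions disfavour radical bromination at the benzylic CH2P.

Step 5
Reactants: 8 diethyl {4-[2-(benzyloxy)-5-bromophenoxy]benzyl}phosphonate; 4 2-(3-ethenylphenoxy)-3-methoxybenzaldehyde
Product: 9 1-(benzyloxy)-4-bromo-2-(4-{(E)-2-[2-(3-ethenylphenoxy)-3-methoxyphenyl]ethenyl}phenoxy)benzene
Conditions: KOtBu (1.1 equiv), THF, 0 °C to rt
Reagents that add atoms: none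
Why: Horner–Wadsworth–Emmons olefination of the benzylic phosphonate anion with a non-enolisable aryl aldehyde should give the E-stilbene, with the vinyl group, aryl bromide and benzyl ether untouched.

Step 6
Reactants: 9 1-(benzyloxy)-4-bromo-2-(4-{(E)-2-[2-(3-ethenylphenoxy)-3-methoxyphenyl]ethenyl}phenoxy)benzene
Product: 11 macrocyclic (E)-stilbene benzyl ether of the target, via B-alkyl-9-BBN adduct 10 (not isolated)
Conditions: 9-BBN (1.3 equiv), THF, 0 °C to rt; then slow addition to PdCl2(dppf) (10 mol %), AsPh3 (10 mol %), Cs2CO3, DMF/THF/H2O, 60 °C, final 2 mM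
Reagents that add atoms: none
Why: 9-BBN should add across the ring C vinyl group of 9 with boron on the terminal carbon to give 10, and after base activation the borate should transmetalate to the aryl–palladium bromide formed by oxidative addition of zerovalent palladium into the ring D C–Br bond, reductive elimination then forging the CH2–C(aryl) bond. The closest known reaction type is the one-pot hydroboration/B-alkyl Suzuki–Miyaura macrocyclisation. The single ring formed, the 18-membered macrocycle, is closed end to end by C(sp3)–C(sp2) reductive elimination from a large palladacycle, not by a transannular event. No stereocentre is created, and the E olefin between rings A and B is carried through unchanged. The step needs chemo- and regioselective hydroboration, which the steric demand of 9-BBN secures (terminal carbon of the styrene, internal stilbene untouched), and ring closure over oligomerisation, which slow addition into dilute catalyst solution and the two bent diaryl ether hinges of 9 secure. The wide bite angle of dppf should hold back β-hydride elimination of the primary alkyl–palladium species.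

Step 7
Reactants: 11 macrocyclic (E)-stilbene benzyl ether of the target
Product: 12 CNP0309263.0 (target)
Conditions: H2 (1 atm), Pd/C (10 wt %), EtOAc/EtOH, rt
Reagents that add atoms: none
Why: Heterogeneous catalytic hydrogenation should saturate the stilbene C=C and hydrogenolyse the benzyl ether in the same operation, no other reducible group being present.

Compound list
1 | 2-fluoro-3-methoxybenzaldehyde | COc1cccc(C=O)c1F | starting material
2 | 3-bromophenol | Oc1cccc(Br)c1 | starting material
3 | 2-(3-bromophenoxy)-3-methoxybenzaldehyde | COc1cccc(C=O)c1Oc1cccc(Br)c1 | intermediate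
4 | 2-(3-ethenylphenoxy)-3-methoxybenzaldehyde | COc1cccc(C=O)c1Oc1cccc(C=C)c1 | intermediate
5 | 2-(benzyloxy)phenol | Oc1ccccc1OCc1ccccc1 | starting material
6 | diethyl (4-bromobenzyl)phosphonate | CCOP(=O)(OCC)Cc1ccc(Br)cc1 | starting material
7 | diethyl {4-[2-(benzyloxy)phenoxy]benzyl}phosphonate | CCOP(=O)(OCC)Cc1ccc(Oc2ccccc2OCc2ccccc2)cc1 | intermediate
8 | diethyl {4-[2-(benzyloxy)-5-bromophenoxy]benzyl}phosphonate | CCOP(=O)(OCC)Cc1ccc(Oc2cc(Br)ccc2OCc2ccccc2)cc1 | intermediate
9 | 1-(benzyloxy)-4-bromo-2-(4-{(E)-2-[2-(3-ethenylphenoxy)-3-methoxyphenyl]ethenyl}phenoxy)benzene (open-chain precursor: ring C vinyl, ring D bromide, E olefin between rings A and B) | COc1cccc(/C=C/c2ccc(Oc3cc(Br)ccc3OCc3ccccc3)cc2)c1Oc1cccc(C=C)c1 | intermediate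
10 | B-alkyl-9-BBN adduct of 9 (ring C vinyl converted into CH2CH2–B of 9-borabicyclo[3.3.1]nonane) | COc1cccc(/C=C/c2ccc(Oc3cc(Br)ccc3OCc3ccccc3)cc2)c1Oc1cccc(CCB2C3CCCC2CCC3)c1 | intermediate
11 | macrocyclic (E)-stilbene benzyl ether (target skeleton with E CH=CH between rings A and B in place of CH2CH2 and OBn in place of the ring D OH) | COc1cccc(/C=C/c2ccc(Oc3cc(CCc4cccc(O5)c4)ccc3OCc3ccccc3)cc2)c15 | intermediate
12 | CNP0309263.0 | COc1cccc2c1Oc1cccc(c1)CCc1ccc(O)c(c1)Oc1ccc(cc1)CC2 | target

Total step count: 7. Longest linear sequence: 5 steps (steps 3, 4, 5, 6, 7, or equally steps 1, 2, 5, 6, 7).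

Steps most likely to fail

Step 6. Intermolecular coupling may outrun ring closure of the chain stiffened by the E olefin, and the alkylborane may be lost by protodeboronation or β-hydride elimination when transmetalation is slow at high dilution. The fallback sets out from 9 and comes back at 12. It saturates the A–B bridge before ring closure and forms the same CH2–C(aryl) bond by a nickel-catalysed reductive coupling instead of through boron. Hydroboration of 9 with 9-BBN (giving 10 in the flask) and oxidation with NaOH/H2O2 should give the 2-hydroxyethyl stilbene F1. Diimide (TsNHNH2, NaOAc, THF/H2O, reflux) should reduce the stilbene without touching the bromide or the benzyl ether, giving the saturated bibenzyl alcohol F2. PPh3, I2 and imidazole (CH2Cl2, 0 °C) should give the primary iodide F3. Reductive cross-electrophile coupling of the alkyl iodide with the ring D bromide (NiI2, 4,4'-di-tert-butyl-2,2'-bipyridine, Zn dust, DMA, 60 °C, slow addition) should close the now fully flexible chain to the saturated macrocyclic benzyl ether F4. Hydrogenolysis under the conditions of step 7 should then give 12.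

Step 4. Bromination may occur at the wrong site: para to the aryloxy oxygen, on ring A, or at the benzylic CH2P by a radical path. The fallback sets out from 5 and comes back at 8, and it also bypasses step 3. Nucleophilic aromatic substitution of 4-fluorobenzaldehyde by 5 (K2CO3, DMF, 120 °C) should give 4-[2-(benzyloxy)phenoxy]benzaldehyde F5. In F5 the formyl group draws the lone pair of the bridging oxygen into ring A and deactivates that ring, so NBS (MeCN, rt) should brominate only para to OBn and give 4-[2-(benzyloxy)-5-bromophenoxy]benzaldehyde F6. NaBH4 (MeOH, 0 °C) should give the benzylic alcohol F7, which ZnI2 and P(OEt)3 (toluene, reflux) should convert directly into phosphonate 8.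

Step 1. Substitution at the C–F bond flanked by two ortho substituents may be sluggish, and the aldehyde may be lost to base-induced disproportionation or condensation at the temperature required. The fallback sets out from 2 and comes back at 3. It uses 2-fluoro-3-methoxybenzonitrile as the electrophile, since the nitrile is the stronger activator and is stable to base. Substitution with 2 (K2CO3, DMSO, 100 °C) should give 2-(3-bromophenoxy)-3-methoxybenzonitrile F8. Half-reduction with DIBAL-H (toluene, −78 °C, then aqueous HCl) should deliver aldehyde 3.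

Further compounds
F1 | step 6 | 2-[3-(2-{(E)-2-[4-(2-(benzyloxy)-5-bromophenoxy)phenyl]ethenyl}-6-methoxyphenoxy)phenyl]ethanol | COc1cccc(/C=C/c2ccc(Oc3cc(Br)ccc3OCc3ccccc3)cc2)c1Oc1cccc(CCO)c1
F2 | step 6 | 2-[3-(2-{2-[4-(2-(benzyloxy)-5-bromophenoxy)phenyl]ethyl}-6-methoxyphenoxy)phenyl]ethanol | COc1cccc(CCc2ccc(Oc3cc(Br)ccc3OCc3ccccc3)cc2)c1Oc1cccc(CCO)c1
F3 | step 6 | 1-(benzyloxy)-4-bromo-2-[4-(2-{2-[3-(2-iodoethyl)phenoxy]-3-methoxyphenyl}ethyl)phenoxy]benzene | COc1cccc(CCc2ccc(Oc3cc(Br)ccc3OCc3ccccc3)cc2)c1Oc1cccc(CCI)c1
F4 | step 6 | O-benzyl ether of the target (saturated macrocycle with OBn on ring D) | COc1cccc2c1Oc1cccc(c1)CCc1ccc(OCc3ccccc3)c(c1)Oc1ccc(cc1)CC2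
F5 | step 4 | 4-[2-(benzyloxy)phenoxy]benzaldehyde | O=Cc1ccc(Oc2ccccc2OCc2ccccc2)cc1
F6 | step 4 | 4-[2-(benzyloxy)-5-bromophenoxy]benzaldehyde | O=Cc1ccc(Oc2cc(Br)ccc2OCc2ccccc2)cc1
F7 | step 4 | {4-[2-(benzyloxy)-5-bromophenoxy]phenyl}methanol | OCc1ccc(Oc2cc(Br)ccc2OCc2ccccc2)cc1
F8 | step 1 | 2-(3-bromophenoxy)-3-methoxybenzonitrile | COc1cccc(C#N)c1Oc1cccc(Br)c1
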